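**Plan**
- The retrosynthesis first cuts the C8–C9 bond of the nonadecyl chain (counted from its CH3 end) into two primary alkyl radicals. Each is traced to an acid one carbon longer: nonanoic acid and 12-(pyrrol-3-yl)dodecanoic acid 11, both as N-hydroxyphthalimide esters.
- Enabling feature: the chain on pyrrole C3 is an unbranched (CH2)18CH3 with no heteroatom, and C8 and C9 have only CH2 neighbours, so both carboxyl handles leave as CO2 without trace. The ring (N1, C2–CO2Me, C3) sits eleven CH2 away and is untouched by a cathodic event, whereas an anodic Kolbe coupling would endanger the electron-rich ring.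
- The second cut is a Barton–Zard disconnection of the pyrrole at C2–C3 and C4–C5, into methyl isocyanoacetate (N1, C2, C5) and a terminal nitroalkene (C3, C4).
- The third cut traces the nitroalkene to a C13 aldehyde ester and nitromethane. The aldehyde ester comes from ozonolysis of the C13=C14 bond of erucic acid: erucic C13 becomes pyrrole C3, C2–C12 become the eleven CH2, and C1 is the radical handle.
- Forward order: benzyl ester, ozonolysis, Henry reaction, acetate, pyrrole ring, hydrogenolysis, redox-active ester, then the chain is joined electrochemically in the last step.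
- Stereochemistry: the target has none; transient stereocentres are made without control and erased on aromatisation.

Key step: step 9

Remark: the target is achiral (no stereocentre, no stereogenic double bond), so a single defined compound is made without stereocontrol. Compounds 5 and 6 are racemic and 9 is a diastereomer mixture.

**Step 1**
Reactants: 1 erucic acid [(Z)-docos-13-enoic acid]
Product: 2 benzyl (Z)-docos-13-enoate
Conditions: BnBr, K2CO3, DMF, rt
Reagents that add atoms: benzyl bromide, BrCc1ccccc1
Why: SN2 O-alkylation of the potassium carboxylate gives a benzyl ester that is orthogonal to the later pyrrole methyl ester and leaves the Z-alkene untouched.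

**Step 2**
Reactants: 2 benzyl (Z)-docos-13-enoate
Product: 3 benzyl 13-oxotridecanoate
Conditions: O3, CH2Cl2, −78 °C (Sudan III end point); then PPh3, −78 °C to rt
Reagents that add atoms: ozone, [O-][O+]=O
Why: Ozonolysis (Criegee mechanism) with reductive work-up cleaves the only C=C bond to the aldehyde ester and nonanal, and the indicator end point protects the far less reactive benzyl ring.

**Step 3**
Reactants: 3 benzyl 13-oxotridecanoate; 4 nitromethane
Product: 5 benzyl 13-hydroxy-14-nitrotetradecanoate (racemic)
Conditions: MeNO2 (excess), KOtBu (cat.), THF/t-BuOH, 0 °C to rt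
Reagents that add atoms: none
Why: Henry (nitroaldol) reaction, in which catalytic base and excess nitromethane favour mono-addition over self-aldol; the carbinol centre is formed racemic on purpose because it is destroyed in step 5.

**Step 4**
Reactants: 5 benzyl 13-hydroxy-14-nitrotetradecanoate
Product: 6 benzyl 13-acetoxy-14-nitrotetradecanoate (racemic)
Conditions: Ac2O, DMAP (cat.), CH2Cl2, 0 °C to rt
Reagents that add atoms: acetic anhydride, CC(=O)OC(C)=O
Why: DMAP-catalysed O-acetylation turns the hydroxyl into a leaving group, giving a storable precursor of the sensitive terminal nitroalkene.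

**Step 5**
Reactants: 6 benzyl 13-acetoxy-14-nitrotetradecanoate; 7 methyl isocyanoacetate
Product: 10 benzyl 12-[2-(methoxycarbonyl)-1H-pyrrol-3-yl]dodecanoate, via nitroalkene 8 (not isolated), via nitropyrroline 9 (not isolated)
Conditions: DBU (2.2 equiv), THF, 0 °C to rt, slow addition of 6
Reagents that add atoms: none
Why: Barton–Zard pyrrole synthesis: DBU eliminates acetic acid to the (E)-nitroalkene, the isocyanoacetate anion adds to its alkyl-bearing carbon, the nitronate closes 5-endo-dig onto the isocyanide carbon, and loss of nitrous acid with tautomerisation gives the pyrrole, so that the chain must end at C3 next to the C2 ester with C4 and C5 unsubstituted.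

**Step 6**
Reactants: 10 benzyl 12-[2-(methoxycarbonyl)-1H-pyrrol-3-yl]dodecanoate
Product: 11 12-[2-(methoxycarbonyl)-1H-pyrrol-3-yl]dodecanoic acid
Conditions: H2 (1 atm), 10% Pd/C, EtOAc, rt
Reagents that add atoms: none
Why: Hydrogenolysis of the benzyl ester under neutral conditions should free the chain-end acid while the aromatic pyrrole and its conjugated methyl ester are not reduced.

**Step 7**
Reactants: 11 12-[2-(methoxycarbonyl)-1H-pyrrol-3-yl]dodecanoic acid
Product: 12 1,3-dioxoisoindolin-2-yl 12-[2-(methoxycarbonyl)-1H-pyrrol-3-yl]dodecanoate
Conditions: N-hydroxyphthalimide, DIC, DMAP (cat.), CH2Cl2, rt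
Reagents that add atoms: N-hydroxyphthalimide, ON1C(=O)c2ccccc2C1=O
Why: Carbodiimide (Steglich-type) esterification gives the redox-active ester, and the pyrrole N–H, deactivated by the C2 ester, should not be acylated without strong base.

**Step 8**
Reactants: 13 nonanoic acid
Product: 14 1,3-dioxoisoindolin-2-yl nonanoate
Conditions: N-hydroxyphthalimide, DIC, DMAP (cat.), CH2Cl2, rt
Reagents that add atoms: N-hydroxyphthalimide, ON1C(=O)c2ccccc2C1=O
Why: The same carbodiimide esterification gives the cheap octyl-radical precursor, which can be made in the excess that step 9 requires.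

**Step 9**
Reactants: 12 1,3-dioxoisoindolin-2-yl 12-[2-(methoxycarbonyl)-1H-pyrrol-3-yl]dodecanoate; 14 1,3-dioxoisoindolin-2-yl nonanoate (3 equiv)
Product: 15 methyl 3-nonadecyl-1H-pyrrole-2-carboxylate
Conditions: NiCl2·6H2O (20 mol%), 2,2':6',2''-terpyridine (20 mol%), AgNO3 (0.3 equiv), NaI, NMP, Mg(+)/RVC(−), constant current, undivided cell, rt
Reagents that add atoms: none
Why: Cathodically generated low-valent Ni(terpyridine), helped by silver nanoparticles deposited in situ on the cathode, transfers single electrons to both N-hydroxyphthalimide esters, each of which fragments to phthalimide anion, CO2 and a primary alkyl radical; the octyl and 11-(pyrrol-3-yl)undecyl radicals are captured at nickel and the dialkylnickel species reductively eliminates the C8–C9 bond, while the magnesium anode supplies the electrons. The closest known reaction type is the Ni-electrocatalytic doubly decarboxylative C(sp3)–C(sp3) coupling of two redox-active esters, the reductive counterpart of the mixed Kolbe electrolysis, which is established for primary–primary pairs. No ring is closed and no stereocentre is formed. The step needs cross- over homo-coupling and chemoselectivity for the two activated esters over the pyrrole: the cheap ester 14 is used in threefold excess so that 12 is consumed mainly as cross-product and the homodimer hexadecane is a non-polar hydrocarbon removed by chromatography, and the event is cathodic at a mild potential at which the oxidation-prone pyrrole ring, its N–H and the C2 methyl ester should be inert, which an anodic Kolbe coupling would not guarantee.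

**Compound list**
1 | erucic acid, (Z)-docos-13-enoic acid | CCCCCCCC/C=C\CCCCCCCCCCCC(=O)O | starting material
2 | benzyl (Z)-docos-13-enoate | CCCCCCCC/C=C\CCCCCCCCCCCC(=O)OCc1ccccc1 | intermediate
3 | benzyl 13-oxotridecanoate | O=CCCCCCCCCCCCC(=O)OCc1ccccc1 | intermediate
4 | nitromethane | C[N+](=O)[O-] | starting material
5 | benzyl 13-hydroxy-14-nitrotetradecanoate (racemic) | O=[N+]([O-])CC(O)CCCCCCCCCCCC(=O)OCc1ccccc1 | intermediate
6 | benzyl 13-acetoxy-14-nitrotetradecanoate (racemic) | CC(=O)OC(C[N+](=O)[O-])CCCCCCCCCCCC(=O)OCc1ccccc1 | intermediate
7 | methyl isocyanoacetate | [C-]#[N+]CC(=O)OC | starting material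
8 | benzyl (E)-14-nitrotetradec-13-enoate | O=[N+]([O-])/C=C/CCCCCCCCCCCC(=O)OCc1ccccc1 | intermediate (not isolated)
9 | methyl 3-[12-(benzyloxy)-12-oxododecyl]-4-nitro-3,4-dihydro-2H-pyrrole-2-carboxylate (diastereomer mixture) | COC(=O)C1N=CC([N+](=O)[O-])C1CCCCCCCCCCCC(=O)OCc1ccccc1 | intermediate (not isolated)
10 | benzyl 12-[2-(methoxycarbonyl)-1H-pyrrol-3-yl]dodecanoate | COC(=O)c1[nH]ccc1CCCCCCCCCCCC(=O)OCc1ccccc1 | intermediate
11 | 12-[2-(methoxycarbonyl)-1H-pyrrol-3-yl]dodecanoic acid | COC(=O)c1[nH]ccc1CCCCCCCCCCCC(=O)O | intermediate
12 | 1,3-dioxoisoindolin-2-yl 12-[2-(methoxycarbonyl)-1H-pyrrol-3-yl]dodecanoate | COC(=O)c1[nH]ccc1CCCCCCCCCCCC(=O)ON1C(=O)c2ccccc2C1=O | intermediate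
13 | nonanoic acid | CCCCCCCCC(=O)O | starting material
14 | 1,3-dioxoisoindolin-2-yl nonanoate | CCCCCCCCC(=O)ON1C(=O)c2ccccc2C1=O | intermediate
15 | methyl 3-nonadecyl-1H-pyrrole-2-carboxylate | CCCCCCCCCCCCCCCCCCCc1cc[nH]c1C(=O)OC | target

**Step count**
Total steps: 9. Longest linear sequence: 8 (steps 1–7 and 9); step 8 is a one-step side branch.

**Steps most likely to fail**

Step 9. The two radicals may pair statistically to homodimers, or the alkyl radical or alkylnickel species may be reduced to the alkane before coupling, which would waste 12. The fallback sets out from 12 and comes back at 15. Compound 12 is coupled in a Ni-catalysed decarboxylative Negishi alkyl–alkyl coupling (NiCl2·glyme, 4,4'-di-tert-butyl-2,2'-bipyridine, THF/DMF, rt) with di-n-octylzinc F1, prepared from octylmagnesium bromide and ZnCl2 in THF. The fixed nucleophile and electrophile roles exclude the homodimer of the pyrrole fragment, and a surplus of the zinc reagent allows for the acidic N–H.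

Step 5. The unhindered aliphatic nitroalkene may oligomerise under base, deconjugate to the allylic nitro isomer, or take up a second isocyanoacetate. The fallback sets out from 3 and comes back at 10 by a tosylglycinate (Kenner-type) pyrrole synthesis. Vinylmagnesium bromide is added to aldehyde 3 (THF, −78 °C) to give benzyl 13-hydroxypentadec-14-enoate F2. Dess–Martin oxidation gives the vinyl ketone benzyl 13-oxopentadec-14-enoate F3. Aza-Michael addition and intramolecular aldol closure with methyl N-tosylglycinate (DBU, THF) give methyl 3-[12-(benzyloxy)-12-oxododecyl]-3-hydroxy-1-tosylpyrrolidine-2-carboxylate F4. Dehydration with POCl3/pyridine gives methyl 3-[12-(benzyloxy)-12-oxododecyl]-1-tosyl-2,5-dihydro-1H-pyrrole-2-carboxylate F5. DBU then eliminates p-toluenesulfinate, and tautomerisation gives 10.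

Step 3. The nitroaldol is reversible, and the enolisable long-chain aldehyde may self-condense or the product may react a second time under base. The fallback sets out from 2 and comes back at 8, avoiding the aldehyde altogether. Ethenolysis of 2 (ethylene, Grubbs first-generation catalyst, CH2Cl2) gives benzyl tetradec-13-enoate F6. Radical nitration of the terminal alkene (AgNO2, TEMPO, 4 Å MS, 1,2-dichloroethane, 70 °C) should give the (E)-nitroalkene 8, here isolated. It is taken into step 5 with methyl isocyanoacetate and only 1.1 equiv of DBU.

**Further compounds**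
F1 | step 9 | di-n-octylzinc | CCCCCCCC[Zn]CCCCCCCC
F2 | step 5 | benzyl 13-hydroxypentadec-14-enoate (racemic) | C=CC(O)CCCCCCCCCCCC(=O)OCc1ccccc1
F3 | step 5 | benzyl 13-oxopentadec-14-enoate | C=CC(=O)CCCCCCCCCCCC(=O)OCc1ccccc1
F4 | step 5 | methyl 3-[12-(benzyloxy)-12-oxododecyl]-3-hydroxy-1-tosylpyrrolidine-2-carboxylate (diastereomer mixture) | COC(=O)C1N(S(=O)(=O)c2ccc(C)cc2)CCC1(O)CCCCCCCCCCCC(=O)OCc1ccccc1
F5 | step 5 | methyl 3-[12-(benzyloxy)-12-oxododecyl]-1-tosyl-2,5-dihydro-1H-pyrrole-2-carboxylate (racemic) | COC(=O)C1N(S(=O)(=O)c2ccc(C)cc2)CC=C1CCCCCCCCCCCC(=O)OCc1ccccc1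
F6 | step 3 | benzyl tetradec-13-enoate | C=CCCCCCCCCCCCC(=O)OCc1ccccc1
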